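**Retrosynthetic overview**

1. Succedaneaflavanone 15 is (2S,2''S)-6,6''-binaringenin. The two benzyl ethers are removed last; before that, both heterocyclic rings C (O1–C2 and O1''–C2'') are disconnected to the bichalcone 13, to be closed by a double enantioselective oxa-Michael addition through the hydroxyls para to the biaryl axis.
2. Key disconnection: C4a–C5 and C4a''–C5'' of both carbocyclic rings A. The bichalcone 13 is the Claisen isomer of the 3,3'-bipyranone 11 (lactone opening by Mg(OMe)2, reclosure on carbon).
3. Structural feature: in each ring A the chain C5(OH)–C6–C7(OH)–C8–C8a(O) is the chain C2–C3–C4–C5–C6 of a 4-hydroxy-2-pyranone, and the biaryl carbon C6 is the nucleophilic pyranone C3. The C6–C6'' axis with its four ortho oxygens can therefore be made early as an unhindered C3–C3' bond between two pyranones.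
4. 11 is cut at the two side-chain CH2–CO bonds (lateral acylation of both 6-methyl groups with a cinnamoyl Weinreb amide) and at C3–C3' (Ullmann homocoupling of the 3-iodide of triacetic acid lactone, O4 masked as methoxymethyl ether).
5. Order of ring formation: pyranone rings (bought), then both rings A in one operation (step 7), then both rings C (step 8).

Key step: step 7

Assumption: the target SMILES fixes C2 and C2'' as S (as in natural naringenin) and gives no descriptor for the C6–C6'' axis, which is therefore treated as not configurationally defined.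
Assumption: the thiourea of step 8 is used as the pseudoenantiomer that delivers the phenol oxygen to the Si face of C-β (2S); a model closure would show the sense of induction.

**Step 1**
Reactants: 1 4-hydroxy-6-methyl-2H-pyran-2-one (triacetic acid lactone)
Product: 2 4-hydroxy-3-iodo-6-methyl-2H-pyran-2-one
Conditions: NIS, MeCN, 0 °C → rt, dark
Reagents that add atoms: N-iodosuccinimide, O=C1CCC(=O)N1I
Why: Electrophilic iodination of the enolised cyclic 1,3-dicarbonyl system: C3, between the lactone carbonyl and the C4 hydroxyl, is the most nucleophilic carbon of this vinylogous acid.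

**Step 2**
Reactants: 2 4-hydroxy-3-iodo-6-methyl-2H-pyran-2-one
Product: 3 3-iodo-4-(methoxymethoxy)-6-methyl-2H-pyran-2-one
Conditions: MOMCl, iPr2NEt, CH2Cl2, 0 °C
Reagents that add atoms: chloromethyl methyl ether, COCCl
Why: O-Alkylation of the acidic C4 enol with a hard electrophile gives the methoxymethyl ether, which removes the acidic proton for the copper coupling and the carbanion step and is later cleaved by mild acid that spares aryl benzyl ethers and enones.

**Step 3**
Reactants: 3 3-iodo-4-(methoxymethoxy)-6-methyl-2H-pyran-2-one (2 equiv)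
Product: 4 4,4'-bis(methoxymethoxy)-6,6'-dimethyl-3,3'-bi(2H-pyran-2-one)
Conditions: activated copper powder, DMF, 100 °C, Ar
Reagents that add atoms: none
Why: Ullmann reductive homocoupling: the C3–I bond of the α-iodo unsaturated lactone is activated for copper insertion by the adjacent carbonyl, and the two coupling carbons are sp2 centres flanked only by oxygen functions, so the later tetra-ortho-oxygenated axis is formed here as a simple bipyranone bond.

**Step 4**
Reactants: 5 4-(benzyloxy)benzaldehyde; 6 diethyl [2-(methoxy(methyl)amino)-2-oxoethyl]phosphonate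
Product: 7 (E)-3-[4-(benzyloxy)phenyl]-N-methoxy-N-methylprop-2-enamide
Conditions: NaH, THF, 0 °C → rt
Reagents that add atoms: none
Why: Horner–Wadsworth–Emmons olefination of an aromatic aldehyde with a stabilised phosphonate anion should give the (E)-configured unsaturated Weinreb amide.

**Step 5**
Reactants: 4 4,4'-bis(methoxymethoxy)-6,6'-dimethyl-3,3'-bi(2H-pyran-2-one); 7 (E)-3-[4-(benzyloxy)phenyl]-N-methoxy-N-methylprop-2-enamide (2.5 equiv)
Product: 10 6,6'-bis[(E)-4-(4-benzyloxyphenyl)-2-oxobut-3-en-1-yl]-4,4'-bis(methoxymethoxy)-3,3'-bi(2H-pyran-2-one), via dilithio bipyranone 8 (not isolated), via bis(lithium alkoxide) adduct 9 (not isolated)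
Conditions: LDA (2.4 equiv), THF, −78 °C; then 7, −78 → −20 °C; aq. NH4Cl
Reagents that add atoms: none
Why: Lateral (vinylogous) deprotonation of both 6-methyl groups by LDA (C3 is blocked) followed by acylation with the Weinreb amide, which reacts by 1,2-addition and, through its chelated tetrahedral adduct, releases the ketone only on work-up, so neither over-addition nor proton transfer to unreacted carbanion interferes.

**Step 6**
Reactants: 10 6,6'-bis[(E)-4-(4-benzyloxyphenyl)-2-oxobut-3-en-1-yl]-4,4'-bis(methoxymethoxy)-3,3'-bi(2H-pyran-2-one)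
Product: 11 6,6'-bis[(E)-4-(4-benzyloxyphenyl)-2-oxobut-3-en-1-yl]-4,4'-dihydroxy-3,3'-bi(2H-pyran-2-one)
Conditions: HCl (1.25 M in MeOH), THF, 0 °C → rt
Reagents that add atoms: none
Why: Acid-catalysed acetal exchange cleaves the two vinylogous methoxymethyl esters, whose pyranone enol is a good leaving group, much faster than aryl benzyl ethers or the enones are touched.

**Step 7**
Reactants: 11 6,6'-bis[(E)-4-(4-benzyloxyphenyl)-2-oxobut-3-en-1-yl]-4,4'-dihydroxy-3,3'-bi(2H-pyran-2-one)
Product: 13 (2E,2'E)-1,1'-(2,2',4,4',6,6'-hexahydroxybiphenyl-3,3'-diyl)bis[3-(4-benzyloxyphenyl)prop-2-en-1-one], via ring-opened dimethyl diester 12 (not isolated)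
Conditions: Mg(OMe)2 (12 equiv, solution in MeOH), MeOH–THF, reflux, Ar; then poured into 1 M HCl at 0 °C, EtOAc extraction
Reagents that add atoms: none
Why: Methoxide, delivered within the magnesium chelate of the 4-oxido pyranone, adds to each lactone carbonyl (C2) and opens the ring to the magnesium enolate of a methyl 3,5,7-trioxo ester; the side-chain methylene carbon, now flanked by two ketones (future C4a), attacks the ester carbon (future C5) in a Claisen (Dieckmann-type) condensation, methoxide is lost and tautomerisation gives the aromatic acylphloroglucinol, so the step is a net isomerisation in which the pyranone ring oxygen becomes the C8a hydroxyl. The closest known reaction is the magnesium methoxide induced conversion of 6-(2-oxoalkyl)-4-hydroxy-2-pyranones into acylphloroglucinols, here run twice in one molecule. Each carbocyclic ring A closes in a 6-exo-trig mode at the ester carbonyl, forming C4a–C5 and C4a''–C5''. No stereocentre is created. The step needs Claisen rather than aldol chemoselectivity: the aldol alternative would join the ester α-carbon, which carries the other half of the molecule, to the cinnamoyl carbonyl and give a quaternary, non-aromatisable and therefore reversible adduct, while magnesium holds the tricarbonyl chain as a chelated enolate that resists retro-Claisen cleavage and is a poor Michael acceptor for methoxide. The polyphenoxide medium keeps both chalcones open, and rapid acidification at 0 °C should allow the bichalcone to be isolated before either ring C closes.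

**Step 8**
Reactants: 13 (2E,2'E)-1,1'-(2,2',4,4',6,6'-hexahydroxybiphenyl-3,3'-diyl)bis[3-(4-benzyloxyphenyl)prop-2-en-1-one]
Product: 14 (2S,2''S)-4',4'''-di-O-benzyl-6,6''-binaringenin
Conditions: N-[3,5-bis(trifluoromethyl)phenyl]thiourea of 9-amino-9-deoxy-epi-quinidine or 9-amino-9-deoxy-epi-quinine (20 mol%, the pseudoenantiomer found to give 2S), toluene–THF (5:1), −20 °C; filtration through acid-washed silica
Reagents that add atoms: none
Why: Proposed new method: a double, regioselective intramolecular oxa-Michael addition under bifunctional amine–thiourea catalysis, in which the thiourea holds the enone carbonyl that is already chelated by the buttressed hydroxyl next to the axis (future C5–OH), the quinuclidine base activates the only other ortho hydroxyl (para to the axis, flanked by C8–H, future O1) and this oxygen adds 6-endo-trig to the Si face of C-β inside the chiral ion pair, so that C2 and C2'' are both set as S by catalyst control, while the hydroxyl ortho to the axis should stay out because it is shielded by the orthogonal neighbouring ring and tied up in the hydrogen bond, in line with the preference of electrophiles for the unhindered ortho hydroxyl of 3-substituted acylphloroglucinols; the closest known reaction is the cinchona thiourea catalysed enantioselective cyclisation of 2'-hydroxychalcones to flavanones, and because the two closures are independent, an error in one half gives the (2R,2''S) diastereomer, which is removable by chromatography.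

**Step 9**
Reactants: 14 (2S,2''S)-4',4'''-di-O-benzyl-6,6''-binaringenin
Product: 15 succedaneaflavanone, (2S,2''S)-6,6''-binaringenin
Conditions: H2 (1 atm), Pd/C (10% palladium on carbon), EtOAc–THF, rt
Reagents that add atoms: none
Why: Catalytic hydrogenolysis of the two aryl benzyl ethers under neutral conditions, which should cleave the O–CH2Ph bonds faster than the cyclic benzylic C2–O1 bonds and, with no base present, cannot open the flavanone rings, so C2 and C2'' are not disturbed.

**Compound list**

1 | 4-hydroxy-6-methyl-2H-pyran-2-one (triacetic acid lactone) | Cc1cc(O)cc(=O)o1 | starting material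
2 | 4-hydroxy-3-iodo-6-methyl-2H-pyran-2-one | Cc1cc(O)c(I)c(=O)o1 | intermediate
3 | 3-iodo-4-(methoxymethoxy)-6-methyl-2H-pyran-2-one | COCOc1cc(C)oc(=O)c1I | intermediate
4 | 4,4'-bis(methoxymethoxy)-6,6'-dimethyl-3,3'-bi(2H-pyran-2-one) | COCOc1cc(C)oc(=O)c1-c1c(OCOC)cc(C)oc1=O | intermediate
5 | 4-(benzyloxy)benzaldehyde | O=Cc1ccc(OCc2ccccc2)cc1 | starting material
6 | diethyl [2-(methoxy(methyl)amino)-2-oxoethyl]phosphonate | CCOP(=O)(OCC)CC(=O)N(C)OC | starting material
7 | (E)-3-[4-(benzyloxy)phenyl]-N-methoxy-N-methylprop-2-enamide | CON(C)C(=O)/C=C/c1ccc(OCc2ccccc2)cc1 | intermediate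
8 | 6,6'-bis(lithiomethyl)-4,4'-bis(methoxymethoxy)-3,3'-bi(2H-pyran-2-one) (dilithio bipyranone) | [Li]Cc1cc(OCOC)c(-c2c(OCOC)cc(C[Li])oc2=O)c(=O)o1 | intermediate
9 | bis(lithium alkoxide) of the twofold tetrahedral adduct of 8 to 7, each side chain CH2–C(OLi)(NMeOMe)–CH=CH–Ar, carbinol carbons undefined | COCOc1cc(CC(O[Li])(N(C)OC)/C=C/c2ccc(OCc3ccccc3)cc2)oc(=O)c1-c1c(OCOC)cc(CC(O[Li])(N(C)OC)/C=C/c2ccc(OCc3ccccc3)cc2)oc1=O | intermediate
10 | 6,6'-bis[(E)-4-(4-benzyloxyphenyl)-2-oxobut-3-en-1-yl]-4,4'-bis(methoxymethoxy)-3,3'-bi(2H-pyran-2-one) | COCOc1cc(CC(=O)/C=C/c2ccc(OCc3ccccc3)cc2)oc(=O)c1-c1c(OCOC)cc(CC(=O)/C=C/c2ccc(OCc3ccccc3)cc2)oc1=O | intermediate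
11 | 6,6'-bis[(E)-4-(4-benzyloxyphenyl)-2-oxobut-3-en-1-yl]-4,4'-dihydroxy-3,3'-bi(2H-pyran-2-one) (key-step precursor) | O=c1oc(CC(=O)/C=C/c2ccc(OCc3ccccc3)cc2)cc(O)c1-c1c(O)cc(CC(=O)/C=C/c2ccc(OCc3ccccc3)cc2)oc1=O | intermediate
12 | dimethyl 2,3-bis[(E)-7-(4-benzyloxyphenyl)-3,5-dioxohept-6-enoyl]butanedioate, present as its magnesium enolate, drawn in the keto form | COC(=O)C(C(=O)CC(=O)CC(=O)/C=C/c1ccc(OCc2ccccc2)cc1)C(C(=O)OC)C(=O)CC(=O)CC(=O)/C=C/c1ccc(OCc2ccccc2)cc1 | intermediate
13 | (2E,2'E)-1,1'-(2,2',4,4',6,6'-hexahydroxybiphenyl-3,3'-diyl)bis[3-(4-benzyloxyphenyl)prop-2-en-1-one] (4,4''-di-O-benzyl 3',3'''-bi(naringenin chalcone), key-step product) | O=C(/C=C/c1ccc(OCc2ccccc2)cc1)c1c(O)cc(O)c(-c2c(O)cc(O)c(C(=O)/C=C/c3ccc(OCc4ccccc4)cc3)c2O)c1O | intermediate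
14 | (2S,2''S)-4',4'''-di-O-benzyl-6,6''-binaringenin | O=C1C[C@@H](c2ccc(OCc3ccccc3)cc2)Oc2cc(O)c(-c3c(O)cc4c(c3O)C(=O)C[C@@H](c3ccc(OCc5ccccc5)cc3)O4)c(O)c21 | intermediate
15 | succedaneaflavanone, (2S,2''S)-6,6''-binaringenin | O=C1C[C@@H](c2ccc(O)cc2)Oc2cc(O)c(-c3c(O)cc4c(c3O)C(=O)C[C@@H](c3ccc(O)cc3)O4)c(O)c21 | target

**Step count and risks**

Total step count: 9. Longest linear sequence: 8 steps (steps 1, 2, 3, 5, 6, 7, 8, 9).

Steps most likely to fail:

1. Step 8 (proposed new method).
   - What may go wrong: the hydroxyl ortho to the axis may compete as the nucleophile (loss of regiocontrol); facial control may be incomplete on a substrate that carries an acidic C7 hydroxyl; the amine may re-open the 5-hydroxyflavanone and erode the configuration at C2.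
   - Fallback (sets out from 13, returns at 14): both rings C are closed without stereocontrol by heating 13 with NaOAc in ethanol, the known base-mediated chalcone–flavanone isomerisation. This should give the 6,6''-linked bis-flavanone dibenzyl ether as a mixture of its stereoisomers F1, beside the 6,8''-linked bis-flavanone dibenzyl ether F2 and the 8,8''-linked bis-flavanone dibenzyl ether F3. F1 is separated from F2 and F3 on silica, and the (2S,2''S) isomer 14 is isolated from F1 by preparative HPLC on an amylose tris(3,5-dimethylphenylcarbamate) phase. The unwanted isomers are re-opened to 13 with cold methanolic KOH followed by acidification and cycled again, since all isomers interconvert through the bichalcone.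

2. Step 7 (key step).
   - What may go wrong: methanolysis of the tricarbonyl side chain (retro-Claisen loss of the cinnamoyl unit); stalling after the first of the two ring closures because the ester α-carbon at the inter-ring bond is hindered; Michael-type diversion of the enone; uncontrolled closure of ring C during acidification.
   - Fallback (sets out from the aldehyde 5 and commercial 2',4',6'-trimethoxyacetophenone F4, returns at 13): the biaryl is made at the acetophenone level and the chalcones by aldol condensation. F4 is iodinated between two methoxy groups (NIS, cat. TFA, MeCN) to 3'-iodo-2',4',6'-trimethoxyacetophenone F5. Classical Ullmann coupling (copper bronze, 220 °C) gives 3,3'-diacetyl-2,2',4,4',6,6'-hexamethoxybiphenyl F6. BBr3 in CH2Cl2 removes all six methyl groups to give 3,3'-diacetylbiphenyl-2,2',4,4',6,6'-hexol F7. MOMCl and NaH in DMF give 3,3'-diacetyl-2,2',4,4',6,6'-hexakis(methoxymethoxy)biphenyl F8. Claisen–Schmidt condensation of F8 with two equivalents of 5 (KOH, EtOH) gives the hexakis(methoxymethyl) ether of the bichalcone F9. HCl in MeOH at 0 °C removes the acetals and gives 13.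

3. Step 3.
   - What may go wrong: reductive loss of iodine instead of C–C coupling, and thermal loss of the methoxymethyl groups at the temperature of the copper coupling.
   - Fallback (sets out from 3, returns at 4): the two halves are differentiated and joined by palladium cross-coupling. One portion of 3 is converted by Miyaura borylation (B2pin2, PdCl2(dppf), KOAc, dioxane, 80 °C) into 4-(methoxymethoxy)-6-methyl-3-(4,4,5,5-tetramethyl-1,3,2-dioxaborolan-2-yl)-2H-pyran-2-one F10, which is coupled with a second portion of 3 by Suzuki–Miyaura reaction (Pd(OAc)2, SPhos, K3PO4, toluene–water, 60 °C) to give 4.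

**Further compounds**

F1 | step 8 | 4',4'''-di-O-benzyl-6,6''-binaringenin, mixture of stereoisomers at C2 and C2'' | O=C1CC(c2ccc(OCc3ccccc3)cc2)Oc2cc(O)c(-c3c(O)cc4c(c3O)C(=O)CC(c3ccc(OCc5ccccc5)cc3)O4)c(O)c21
F2 | step 8 | 4',4'''-di-O-benzyl-6,8''-binaringenin, mixture of stereoisomers | O=C1CC(c2ccc(OCc3ccccc3)cc2)Oc2cc(O)c(-c3c(O)cc(O)c4c3OC(c3ccc(OCc5ccccc5)cc3)CC4=O)c(O)c21
F3 | step 8 | 4',4'''-di-O-benzyl-8,8''-binaringenin, mixture of stereoisomers | O=C1CC(c2ccc(OCc3ccccc3)cc2)Oc2c(-c3c(O)cc(O)c4c3OC(c3ccc(OCc5ccccc5)cc3)CC4=O)c(O)cc(O)c21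
F4 | step 7 | 2',4',6'-trimethoxyacetophenone | CC(=O)c1c(OC)cc(OC)cc1OC
F5 | step 7 | 3'-iodo-2',4',6'-trimethoxyacetophenone | CC(=O)c1c(OC)cc(OC)c(I)c1OC
F6 | step 7 | 3,3'-diacetyl-2,2',4,4',6,6'-hexamethoxybiphenyl | CC(=O)c1c(OC)cc(OC)c(-c2c(OC)cc(OC)c(C(C)=O)c2OC)c1OC
F7 | step 7 | 3,3'-diacetylbiphenyl-2,2',4,4',6,6'-hexol | CC(=O)c1c(O)cc(O)c(-c2c(O)cc(O)c(C(C)=O)c2O)c1O
F8 | step 7 | 3,3'-diacetyl-2,2',4,4',6,6'-hexakis(methoxymethoxy)biphenyl | CC(=O)c1c(OCOC)cc(OCOC)c(-c2c(OCOC)cc(OCOC)c(C(C)=O)c2OCOC)c1OCOC
F9 | step 7 | hexakis(methoxymethyl) ether of bichalcone 13 | O=C(/C=C/c1ccc(OCc2ccccc2)cc1)c1c(OCOC)cc(OCOC)c(-c2c(OCOC)cc(OCOC)c(C(=O)/C=C/c3ccc(OCc4ccccc4)cc3)c2OCOC)c1OCOC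
F10 | step 3 | 4-(methoxymethoxy)-6-methyl-3-(4,4,5,5-tetramethyl-1,3,2-dioxaborolan-2-yl)-2H-pyran-2-one | COCOc1cc(C)oc(=O)c1B1OC(C)(C)C(C)(C)O1
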